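**Plan**
- Retrosynthetic cuts, in order: the C3–O acyl bond (angelate) and C13=C14 (olefination); C4–C18 (formaldehyde aldol on a ring A enolate); then C1–C2 and C3–C4 together, which removes ring A as a two-carbon vinylboronate; C8=C17 and C4≡C19; finally ring B by a Diels–Alder cut (C5–C6, C9–C10).
- Forward: ring B is made first by cycloaddition of a 2-silyloxydiene (already carrying C11–C13 and C16) with a formyl-substituted methacrylate. Ring A is then annulated onto it in one radical chain event, followed by C18, the C3 alcohol, the side-chain enoate and the angelate.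
- Enabling feature: in ring A, C1 is a CH2 on the quaternary C10, so its radical cannot fragment or close a small ring. C3 is the oxygen-bearing carbon (boron stands in for O). C4 carries the one-carbon branch C19, so C4≡C19 can be the radical acceptor. C1 and C4 sit trans-diequatorial on ring B.
- Stereochemistry: C5, C9 and C10 come from a catalyst-controlled, formyl-endo Diels–Alder of an E dienophile. C4 comes from equatorial attack of formaldehyde on the enolate, anti to the axial C10 methyl. C3 comes from axial hydride delivery. The Z ester comes from angelic acid itself and the E enoate from the olefination.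

Key step: step 11

Remark (numbering): atoms carry labdane numbers. Ring A is C1–C5 plus C10; ring B is C5–C10; C17 is the methylene carbon on C8; C18 is the oxygen-bearing carbon on C4 (trans to the C10 methyl); C19 is the methyl on C4; C20 is the methyl on C10; C11–C16 are the side chain on C9. "Nor" names count the carbons still missing.

Remark (assumption): in step 6 the enantiomer of the oxazaborolidinium catalyst is taken that gives 10; the facial sense follows the usual model for bound enals and is to be confirmed by correlation on the first run.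

Step 1
Reactants: 1 2-(3-chloropropyl)-2-methyl-1,3-dioxolane; 2 acrolein
Product: 3 6-(2-methyl-1,3-dioxolan-2-yl)hex-1-en-3-ol (racemic)
Conditions: Mg, I2 (cat.), THF, reflux; then 2, −78 °C → 0 °C; aq. NH4Cl
Reagents that add atoms: none
Why: Grignard 1,2-addition to the aldehyde, with the ketal masking the future C13 ketone; the carbinol centre is lost in step 2, so no stereocontrol is needed.

Step 2
Reactants: 3 6-(2-methyl-1,3-dioxolan-2-yl)hex-1-en-3-ol
Product: 4 6-(2-methyl-1,3-dioxolan-2-yl)hex-1-en-3-one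
Conditions: Dess–Martin periodinane, NaHCO3, CH2Cl2, 0 °C; used at once
Reagents that add atoms: none
Why: Dess–Martin oxidation of the allylic alcohol to the vinyl ketone under buffered conditions that spare the ketal.

Step 3
Reactants: 4 6-(2-methyl-1,3-dioxolan-2-yl)hex-1-en-3-one
Product: 5 (3Z)-6-(2-methyl-1,3-dioxolan-2-yl)-3-(triisopropylsilyloxy)hexa-1,3-diene
Conditions: i-Pr3SiOTf, Et3N, CH2Cl2, 0 °C → rt
Reagents that add atoms: triisopropylsilyl triflate, CC(C)[Si](OS(=O)(=O)C(F)(F)F)(C(C)C)C(C)C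
Why: Soft enolization (silyl triflate and amine) at the only enolizable position gives the 2-silyloxydiene, Z at the new double bond (silyloxy cis to the chain), which places the chain on the outside of the s-cis diene.

Step 4
Reactants: 6 ethyl 2-(triphenylphosphoranylidene)propanoate; 7 2,2-dimethoxyacetaldehyde
Product: 8 ethyl (2E)-4,4-dimethoxy-2-methylbut-2-enoate
Conditions: CH2Cl2, rt (7 as 60% aq. solution)
Reagents that add atoms: none
Why: Wittig reaction of a stabilized ylide, E-selective (ester trans to the acetal carbon).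

Step 5
Reactants: 8 ethyl (2E)-4,4-dimethoxy-2-methylbut-2-enoate
Product: 9 ethyl (2E)-2-methyl-4-oxobut-2-enoate
Conditions: Amberlyst-15, acetone/H2O, rt
Reagents that add atoms: water, O
Why: Acid hydrolysis of the dimethyl acetal; the E double bond, conjugated to both carbonyls, is kept.

Step 6
Reactants: 5 (3Z)-6-(2-methyl-1,3-dioxolan-2-yl)-3-(triisopropylsilyloxy)hexa-1,3-diene; 9 ethyl (2E)-2-methyl-4-oxobut-2-enoate
Product: 10 ethyl (1S,2S,6S)-6-formyl-1-methyl-2-[2-(2-methyl-1,3-dioxolan-2-yl)ethyl]-3-(triisopropylsilyloxy)cyclohex-3-ene-1-carboxylate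
Conditions: o-tolyl oxazaborolidinium triflimide from diphenylprolinol (20 mol%), CH2Cl2, −78 → −40 °C
Reagents that add atoms: none
Why: Normal-demand Diels–Alder in which the silyloxy group sends the substituted diene terminus (C9) to the carbon β to the catalyst-bound formyl group (C10), the E geometry of 9 fixes C5/C10 (formyl trans to ester), the formyl-endo transition state places the C9 chain cis to the C10 methyl, and the chiral cation selects the diene face.

Step 7
Reactants: 10 ethyl (1S,2S,6S)-6-formyl-1-methyl-2-[2-(2-methyl-1,3-dioxolan-2-yl)ethyl]-3-(triisopropylsilyloxy)cyclohex-3-ene-1-carboxylate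
Product: 12 ethyl (1R,2S,6R)-6-ethynyl-1-methyl-2-[2-(2-methyl-1,3-dioxolan-2-yl)ethyl]-3-oxocyclohexane-1-carboxylate, via alkynyl silyl enol ether 11 (not isolated)
Conditions: dimethyl (1-diazo-2-oxopropyl)phosphonate, K2CO3, MeOH, 0 °C → rt; then AcOH, Bu4NF, THF, 0 °C
Reagents that add atoms: dimethyl (1-diazo-2-oxopropyl)phosphonate, CC(=O)C(=[N+]=[N-])P(=O)(OC)OC
Why: Seyferth–Gilbert homologation (Ohira–Bestmann reagent) should turn the formyl group into the terminal alkyne C4≡C19 faster than C5 epimerizes, after which buffered fluoride frees the C8 ketone by protonation at C7 and leaves C9 untouched.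

Step 8
Reactants: 12 ethyl (1R,2S,6R)-6-ethynyl-1-methyl-2-[2-(2-methyl-1,3-dioxolan-2-yl)ethyl]-3-oxocyclohexane-1-carboxylate
Product: 13 ethyl (1S,2R,6R)-6-ethynyl-1-methyl-3-methylidene-2-[2-(2-methyl-1,3-dioxolan-2-yl)ethyl]cyclohexane-1-carboxylate
Conditions: Zn, CH2Br2, TiCl4, THF/CH2Cl2, 0 °C → rt
Reagents that add atoms: dibromomethane, BrCBr
Why: Non-basic zinc–titanium methylenation (Lombardo) converts the ketone, not the ester, into the C8=C17 methylene without enolizing C9.

Step 9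
Reactants: 13 ethyl (1S,2R,6R)-6-ethynyl-1-methyl-3-methylidene-2-[2-(2-methyl-1,3-dioxolan-2-yl)ethyl]cyclohexane-1-carboxylate
Product: 14 [(1S,2R,6R)-6-ethynyl-1-methyl-3-methylidene-2-[2-(2-methyl-1,3-dioxolan-2-yl)ethyl]cyclohexyl]methanol
Conditions: LiAlH4, THF, 0 °C → rt
Reagents that add atoms: none
Why: Hydride reduction of the neopentyl ester to the primary alcohol (C1); alkyne, alkene and ketal are inert.

Step 10
Reactants: 14 [(1S,2R,6R)-6-ethynyl-1-methyl-3-methylidene-2-[2-(2-methyl-1,3-dioxolan-2-yl)ethyl]cyclohexyl]methanol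
Product: 15 2-{2-[(1R,2S,3R)-3-ethynyl-2-(iodomethyl)-2-methyl-6-methylidenecyclohexyl]ethyl}-2-methyl-1,3-dioxolane
Conditions: PPh3, I2, imidazole, toluene, 70 °C
Reagents that add atoms: iodine, II
Why: Appel-type iodination of the neopentyl alcohol, a slow SN2 displacement forced by heat, gives the radical precursor.

Step 11
Reactants: 15 2-{2-[(1R,2S,3R)-3-ethynyl-2-(iodomethyl)-2-methyl-6-methylidenecyclohexyl]ethyl}-2-methyl-1,3-dioxolane; 16 4,4,5,5-tetramethyl-2-vinyl-1,3,2-dioxaborolane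
Product: 18 (3R,5R,9R,10S)-13,13-(ethylenedioxy)-3-(4,4,5,5-tetramethyl-1,3,2-dioxaborolan-2-yl)-14,15,18-trinorlabda-4(19),8(17)-diene, via α-boryl radical 17 (not isolated)
Conditions: 16 (5 equiv), (Me3Si)3SiH (1.5 equiv, syringe pump, 8 h), AIBN (0.3 equiv), benzene, 80 °C, 0.05 M
Reagents that add atoms: none
Why: Proposed new method: the silyl radical abstracts iodine from 15 to give the neopentyl C1 radical, which cannot close on the alkyne (4-exo or 5-endo) or fragment and so adds to the CH2 terminus of 16 (bond C1–C2); the α-boryl C3 radical 17 then attacks the internal alkyne carbon (bond C3–C4) and the σ-vinyl radical takes hydrogen from the silane to leave the C4=C19 methylene. The closest known reaction types are the Giese addition of alkyl radicals to vinylboronates and the exo cyclizations of α-boryl radicals, merged here into one radical [4+2] annulation. Ring A closes in the 6-exo-dig mode through a chair-like transition state. The trans ring fusion is inherited, because the C1 arm on C10 and the alkyne on C5 are trans-diequatorial on ring B; the only new stereocentre, C3, should carry boron equatorially (pseudo-equatorial in the chair) and is erased in step 13 in any case. The step needs the bimolecular addition to outrun reduction of the C1 radical, and the ring closure to outrun reduction, 1,5-hydrogen transfer from C5–H and oligomerization of 17; excess 16, slow silane addition, the polarity match of each addition and the gauche pre-organization of the two arms are meant to secure this.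

Step 12
Reactants: 18 (3R,5R,9R,10S)-13,13-(ethylenedioxy)-3-(4,4,5,5-tetramethyl-1,3,2-dioxaborolan-2-yl)-14,15,18-trinorlabda-4(19),8(17)-diene
Product: 19 (3R,5S,9R,10S)-13,13-(ethylenedioxy)-14,15,18-trinorlabda-4(19),8(17)-dien-3-ol
Conditions: H2O2 (30% aq.), NaOH, THF, 0 °C
Reagents that add atoms: hydrogen peroxide, OO
Why: Stereoretentive oxidation of the C–B bond (1,2-shift of C3 from boron to oxygen) without allylic transposition, installing the C3 oxygen.

Step 13
Reactants: 19 (3R,5S,9R,10S)-13,13-(ethylenedioxy)-14,15,18-trinorlabda-4(19),8(17)-dien-3-ol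
Product: 20 (5S,9R,10S)-13,13-(ethylenedioxy)-14,15,18-trinorlabda-4(19),8(17)-dien-3-one
Conditions: Dess–Martin periodinane, NaHCO3, CH2Cl2, 0 °C; used at once
Reagents that add atoms: none
Why: Dess–Martin oxidation to the s-cis α-methylene ketone, which erases the C3 centre and sets up a regiodefined enolate.

Step 14
Reactants: 20 (5S,9R,10S)-13,13-(ethylenedioxy)-14,15,18-trinorlabda-4(19),8(17)-dien-3-one
Product: 23 (4S,5S,9R,10S)-13,13-(ethylenedioxy)-18-(triisopropylsilyloxy)-14,15-dinorlabd-8(17)-en-3-one, via lithium enolate 21 (not isolated), via β-hydroxy ketone 22 (not isolated)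
Conditions: LiBH(s-Bu)3, THF, −78 °C; CH2O (monomer in THF), −78 → −45 °C; i-Pr3SiOTf, 2,6-lutidine, −78 → 0 °C
Reagents that add atoms: formaldehyde, C=O; triisopropylsilyl triflate, CC(C)[Si](OS(=O)(=O)C(F)(F)F)(C(C)C)C(C)C
Why: Conjugate hydride addition to the exocyclic enone makes C19 the methyl and gives the C3–C4 enolate regiospecifically, formaldehyde attacks C4 from the face anti to the axial C10 methyl (equatorial attack, as in reductive alkylations of 4-methyl-3-keto decalins) so that C18 is equatorial and C19 axial, and the alkoxide is silylated in the same flask.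

Step 15
Reactants: 23 (4S,5S,9R,10S)-13,13-(ethylenedioxy)-18-(triisopropylsilyloxy)-14,15-dinorlabd-8(17)-en-3-one
Product: 25 (3R,4S,5S,9R,10S)-3-hydroxy-18-(triisopropylsilyloxy)-14,15-dinorlabd-8(17)-en-13-one, via hydroxy ketal 24 (not isolated)
Conditions: NaBH4, MeOH/THF, 0 °C; then 1 M HCl (aq.), rt
Reagents that add atoms: water, O
Why: NaBH4 delivers hydride axially, from the face free of the two axial methyls, to give the equatorial 3-alcohol, and aqueous acid then hydrolyses the dioxolane to the C13 methyl ketone.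

Step 16
Reactants: 25 (3R,4S,5S,9R,10S)-3-hydroxy-18-(triisopropylsilyloxy)-14,15-dinorlabd-8(17)-en-13-one; 26 allyl 2-(diethoxyphosphoryl)acetate
Product: 27 allyl (3R,4S,5S,9R,10S,13E)-3-hydroxy-18-(triisopropylsilyloxy)labda-8(17),13-dien-15-oate
Conditions: NaH, THF, 0 → 45 °C
Reagents that add atoms: none
Why: Horner–Wadsworth–Emmons olefination of the methyl ketone, E-selective (ester trans to the C12 chain); any minor Z isomer is to be removed by chromatography.

Step 17
Reactants: 27 allyl (3R,4S,5S,9R,10S,13E)-3-hydroxy-18-(triisopropylsilyloxy)labda-8(17),13-dien-15-oate; 28 angelic acid ((2Z)-2-methylbut-2-enoic acid)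
Product: 30 allyl (3R,4S,5S,9R,10S,13E)-3-[(2Z)-2-methylbut-2-enoyloxy]-18-(triisopropylsilyloxy)labda-8(17),13-dien-15-oate, via mixed anhydride 29 (not isolated)
Conditions: 28, 2,4,6-trichlorobenzoyl chloride, Et3N, toluene, rt; then 27, 75 °C
Reagents that add atoms: none
Why: Yamaguchi mixed-anhydride acylation without a nucleophilic catalyst should acylate the hindered equatorial alcohol at the less hindered angeloyl carbonyl and avoid Z-to-E isomerization.

Step 18
Reactants: 30 allyl (3R,4S,5S,9R,10S,13E)-3-[(2Z)-2-methylbut-2-enoyloxy]-18-(triisopropylsilyloxy)labda-8(17),13-dien-15-oate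
Product: 32 (3R,4S,5S,9R,10S,13E)-18-hydroxy-3-[(2Z)-2-methylbut-2-enoyloxy]labda-8(17),13-dien-15-oic acid (target), via silyl ether acid 31 (not isolated)
Conditions: Pd(PPh3)4 (5 mol%), PhSiH3, THF, rt; then HF·pyridine, pyridine, 0 °C → rt
Reagents that add atoms: none
Why: Pd-catalysed allyl transfer to the silane frees the acid under neutral conditions and HF·pyridine then cleaves the silyl ester and the triisopropylsilyl ether; no base is present, so the angelate should neither migrate to O18 nor isomerize.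

**Compound list**
1 | 2-(3-chloropropyl)-2-methyl-1,3-dioxolane | CC1(CCCCl)OCCO1 | starting material
2 | acrolein (prop-2-enal) | C=CC=O | starting material
3 | 6-(2-methyl-1,3-dioxolan-2-yl)hex-1-en-3-ol (racemic) | C=CC(O)CCCC1(C)OCCO1 | intermediate
4 | 6-(2-methyl-1,3-dioxolan-2-yl)hex-1-en-3-one | C=CC(=O)CCCC1(C)OCCO1 | intermediate
5 | (3Z)-6-(2-methyl-1,3-dioxolan-2-yl)-3-(triisopropylsilyloxy)hexa-1,3-diene | C=C/C(O[Si](C(C)C)(C(C)C)C(C)C)=C/CCC1(C)OCCO1 | intermediate
6 | ethyl 2-(triphenylphosphoranylidene)propanoate | CCOC(=O)C(C)=P(c1ccccc1)(c1ccccc1)c1ccccc1 | starting material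
7 | 2,2-dimethoxyacetaldehyde | COC(OC)C=O | starting material
8 | ethyl (2E)-4,4-dimethoxy-2-methylbut-2-enoate | CCOC(=O)/C(C)=C/C(OC)OC | intermediate
9 | ethyl (2E)-2-methyl-4-oxobut-2-enoate | CCOC(=O)/C(C)=C/C=O | intermediate
10 | ethyl (1S,2S,6S)-6-formyl-1-methyl-2-[2-(2-methyl-1,3-dioxolan-2-yl)ethyl]-3-(triisopropylsilyloxy)cyclohex-3-ene-1-carboxylate | CC(C)[Si](OC1=CC[C@H](C=O)[C@@](C)(C(=O)OCC)[C@@H]1CCC2(C)OCCO2)(C(C)C)C(C)C | intermediate
11 | ethyl (1R,2S,6R)-6-ethynyl-1-methyl-2-[2-(2-methyl-1,3-dioxolan-2-yl)ethyl]-3-(triisopropylsilyloxy)cyclohex-3-ene-1-carboxylate (not isolated) | CC(C)[Si](OC1=CC[C@H](C#C)[C@@](C)(C(=O)OCC)[C@@H]1CCC2(C)OCCO2)(C(C)C)C(C)C | intermediate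
12 | ethyl (1R,2S,6R)-6-ethynyl-1-methyl-2-[2-(2-methyl-1,3-dioxolan-2-yl)ethyl]-3-oxocyclohexane-1-carboxylate | O=C1CC[C@H](C#C)[C@@](C)(C(=O)OCC)[C@@H]1CCC2(C)OCCO2 | intermediate
13 | ethyl (1S,2R,6R)-6-ethynyl-1-methyl-3-methylidene-2-[2-(2-methyl-1,3-dioxolan-2-yl)ethyl]cyclohexane-1-carboxylate | C=C1CC[C@H](C#C)[C@@](C)(C(=O)OCC)[C@@H]1CCC2(C)OCCO2 | intermediate
14 | [(1S,2R,6R)-6-ethynyl-1-methyl-3-methylidene-2-[2-(2-methyl-1,3-dioxolan-2-yl)ethyl]cyclohexyl]methanol | C=C1CC[C@H](C#C)[C@@](C)(CO)[C@@H]1CCC2(C)OCCO2 | intermediate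
15 | 2-{2-[(1R,2S,3R)-3-ethynyl-2-(iodomethyl)-2-methyl-6-methylidenecyclohexyl]ethyl}-2-methyl-1,3-dioxolane | C=C1CC[C@H](C#C)[C@@](C)(CI)[C@@H]1CCC2(C)OCCO2 | intermediate
16 | 4,4,5,5-tetramethyl-2-vinyl-1,3,2-dioxaborolane (vinylboronic acid pinacol ester) | C=CB1OC(C)(C)C(C)(C)O1 | starting material
17 | α-boryl radical: 15 with CH2I replaced by CH2CH2CH(·)B(pin) (not isolated) | C=C1CC[C@H](C#C)[C@@](C)(CC[CH]B2OC(C)(C)C(C)(C)O2)[C@@H]1CCC3(C)OCCO3 | intermediate
18 | (3R,5R,9R,10S)-13,13-(ethylenedioxy)-3-(4,4,5,5-tetramethyl-1,3,2-dioxaborolan-2-yl)-14,15,18-trinorlabda-4(19),8(17)-diene (trans-decalin, boron equatorial) | C=C1CC[C@H]2[C@@](C)(CC[C@@H](B3OC(C)(C)C(C)(C)O3)C2=C)[C@@H]1CCC4(C)OCCO4 | intermediate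
19 | (3R,5S,9R,10S)-13,13-(ethylenedioxy)-14,15,18-trinorlabda-4(19),8(17)-dien-3-ol | C=C1CC[C@H]2[C@@](C)(CC[C@@H](O)C2=C)[C@@H]1CCC3(C)OCCO3 | intermediate
20 | (5S,9R,10S)-13,13-(ethylenedioxy)-14,15,18-trinorlabda-4(19),8(17)-dien-3-one | C=C1CC[C@H]2[C@@](C)(CCC(=O)C2=C)[C@@H]1CCC3(C)OCCO3 | intermediate
21 | lithium (5S,9R,10S)-13,13-(ethylenedioxy)-14,15,18-trinorlabda-3,8(17)-dien-3-olate (not isolated) | C=C1CC[C@H]2[C@@](C)(CCC([O-])=C2C)[C@@H]1CCC3(C)OCCO3.[Li+] | intermediate
22 | (4S,5S,9R,10S)-13,13-(ethylenedioxy)-18-hydroxy-14,15-dinorlabd-8(17)-en-3-one (formed as its lithium alkoxide, not isolated) | C=C1CC[C@H]2[C@@](C)(CCC(=O)[C@]2(C)CO)[C@@H]1CCC3(C)OCCO3 | intermediate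
23 | (4S,5S,9R,10S)-13,13-(ethylenedioxy)-18-(triisopropylsilyloxy)-14,15-dinorlabd-8(17)-en-3-one | C=C1CC[C@H]2[C@@](C)(CCC(=O)[C@]2(C)CO[Si](C(C)C)(C(C)C)C(C)C)[C@@H]1CCC3(C)OCCO3 | intermediate
24 | (3R,4S,5S,9R,10S)-13,13-(ethylenedioxy)-18-(triisopropylsilyloxy)-14,15-dinorlabd-8(17)-en-3-ol (not isolated) | C=C1CC[C@H]2[C@@](C)(CC[C@@H](O)[C@]2(C)CO[Si](C(C)C)(C(C)C)C(C)C)[C@@H]1CCC3(C)OCCO3 | intermediate
25 | (3R,4S,5S,9R,10S)-3-hydroxy-18-(triisopropylsilyloxy)-14,15-dinorlabd-8(17)-en-13-one | C=C1CC[C@H]2[C@@](C)(CC[C@@H](O)[C@]2(C)CO[Si](C(C)C)(C(C)C)C(C)C)[C@@H]1CCC(C)=O | intermediate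
26 | allyl 2-(diethoxyphosphoryl)acetate | C=CCOC(=O)CP(=O)(OCC)OCC | starting material
27 | allyl (3R,4S,5S,9R,10S,13E)-3-hydroxy-18-(triisopropylsilyloxy)labda-8(17),13-dien-15-oate | C=C1CC[C@H]2[C@@](C)(CC[C@@H](O)[C@]2(C)CO[Si](C(C)C)(C(C)C)C(C)C)[C@@H]1CC/C(C)=C/C(=O)OCC=C | intermediate
28 | angelic acid, (2Z)-2-methylbut-2-enoic acid | C/C=C(/C)C(=O)O | starting material
29 | (2Z)-2-methylbut-2-enoic 2,4,6-trichlorobenzoic anhydride (not isolated) | C/C=C(/C)C(=O)OC(=O)c1c(Cl)cc(Cl)cc1Cl | intermediate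
30 | allyl (3R,4S,5S,9R,10S,13E)-3-[(2Z)-2-methylbut-2-enoyloxy]-18-(triisopropylsilyloxy)labda-8(17),13-dien-15-oate | C=C1CC[C@H]2[C@@](C)(CC[C@@H](OC(=O)/C(C)=C\C)[C@]2(C)CO[Si](C(C)C)(C(C)C)C(C)C)[C@@H]1CC/C(C)=C/C(=O)OCC=C | intermediate
31 | (3R,4S,5S,9R,10S,13E)-3-[(2Z)-2-methylbut-2-enoyloxy]-18-(triisopropylsilyloxy)labda-8(17),13-dien-15-oic acid (formed as its phenylsilyl ester, not isolated) | C=C1CC[C@H]2[C@@](C)(CC[C@@H](OC(=O)/C(C)=C\C)[C@]2(C)CO[Si](C(C)C)(C(C)C)C(C)C)[C@@H]1CC/C(C)=C/C(=O)O | intermediate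
32 | (3R,4S,5S,9R,10S,13E)-18-hydroxy-3-[(2Z)-2-methylbut-2-enoyloxy]labda-8(17),13-dien-15-oic acid | C=C1CC[C@H]2[C@@](C)(CC[C@@H](OC(=O)/C(C)=C\C)[C@]2(C)CO)[C@@H]1CC/C(C)=C/C(=O)O | target

**Step count and risks**
Total step count: 18. Longest linear sequence: 16 (steps 1–3, then 6–18).

1. Step 11 (Proposed new method). What may go wrong: the α-boryl radical is reduced by the silane, takes the propargylic hydrogen from C5 by 1,5-transfer, or oligomerizes with the vinylboronate before the 6-exo-dig closure. Fallback with known chemistry, from 15 and returning at 19 (and so at 20): 15 and 16 are combined under plain reductive Giese conditions (Bu3SnH or (Me3Si)3SiH in one portion, AIBN), where reduction of the α-boryl radical is the wanted event, to give the open-chain pinacol boronate F1. H2O2/NaOH gives the primary alcohol F2 and Dess–Martin periodinane the ynal F3. A Ni(cod)2/PBu3-catalysed reductive alkyne–aldehyde cyclization with Et3SiH, a known route to 2-methylenecycloalkanols, then makes the C3–C4 bond and gives the triethylsilyl ether F4 as a mixture at C3. Bu4NF frees 19 together with its C3 epimer F5, and step 13 oxidizes both to 20.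

2. Step 6. What may go wrong: poor facial discrimination by the catalyst on a trisubstituted dienophile, or addition of the silyl dienol ether to the activated formyl group (aldol or hetero-Diels–Alder) in place of cycloaddition at the C=C bond. Fallback, from 5 and 9 and returning at 14: 5 and 9 are heated without catalyst (toluene, 90 °C) to give 10 as the racemate, that is together with its mirror image ent-10 F6. Steps 7 to 9 are run unchanged on the racemate, which carries along the mirror-image alkynyl silyl enol ether ent-11 F7, ketone ent-12 F8, methylene ester ent-13 F9 and alcohol ent-14 F10. The racemic alcohol is esterified with (S)-2-methoxy-2-phenylacetic acid (DCC, DMAP) to the diastereomeric esters, the O-methylmandelate of 14 F11 and the O-methylmandelate of ent-14 F12, which are separated by chromatography. K2CO3 in MeOH on F11 returns 14 as a single enantiomer.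

3. Step 17. What may go wrong: slow acylation of the hindered C3 hydroxyl, during which the mixed anhydride or the product isomerizes from the Z (angelate) to the E (tiglate) geometry. Fallback, from 27 and returning at 30: 27 is acylated with 2-[bis(2,2,2-trifluoroethoxy)phosphoryl]propanoic acid (DCC, DMAP), which cannot isomerize, to the phosphonopropanoate ester F13. KN(SiMe3)2 with 18-crown-6, then acetaldehyde at −78 °C (Still–Gennari olefination), builds the Z double bond on the alcohol and gives 30.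

**Further compounds**
F1 | step 11 | 2-{3-[(1S,2R,6R)-6-ethynyl-1-methyl-3-methylidene-2-[2-(2-methyl-1,3-dioxolan-2-yl)ethyl]cyclohexyl]propyl}-4,4,5,5-tetramethyl-1,3,2-dioxaborolane | C=C1CC[C@H](C#C)[C@@](C)(CCCB2OC(C)(C)C(C)(C)O2)[C@@H]1CCC3(C)OCCO3
F2 | step 11 | 3-[(1S,2R,6R)-6-ethynyl-1-methyl-3-methylidene-2-[2-(2-methyl-1,3-dioxolan-2-yl)ethyl]cyclohexyl]propan-1-ol | C=C1CC[C@H](C#C)[C@@](C)(CCCO)[C@@H]1CCC2(C)OCCO2
F3 | step 11 | 3-[(1S,2R,6R)-6-ethynyl-1-methyl-3-methylidene-2-[2-(2-methyl-1,3-dioxolan-2-yl)ethyl]cyclohexyl]propanal | C=C1CC[C@H](C#C)[C@@](C)(CCC=O)[C@@H]1CCC2(C)OCCO2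
F4 | step 11 | (5S,9R,10S)-13,13-(ethylenedioxy)-3-(triethylsilyloxy)-14,15,18-trinorlabda-4(19),8(17)-diene (both C3 epimers) | C=C1CC[C@H]2[C@@](C)(CCC(O[Si](CC)(CC)CC)C2=C)[C@@H]1CCC3(C)OCCO3
F5 | step 11 | (3S,5S,9R,10S)-13,13-(ethylenedioxy)-14,15,18-trinorlabda-4(19),8(17)-dien-3-ol (C3 epimer of 19) | C=C1CC[C@H]2[C@@](C)(CC[C@H](O)C2=C)[C@@H]1CCC3(C)OCCO3
F6 | step 6 | ent-10, ethyl (1R,2R,6R)-6-formyl-1-methyl-2-[2-(2-methyl-1,3-dioxolan-2-yl)ethyl]-3-(triisopropylsilyloxy)cyclohex-3-ene-1-carboxylate | CC(C)[Si](OC1=CC[C@@H](C=O)[C@](C)(C(=O)OCC)[C@H]1CCC2(C)OCCO2)(C(C)C)C(C)C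
F7 | step 6 | ent-11, ethyl (1S,2R,6S)-6-ethynyl-1-methyl-2-[2-(2-methyl-1,3-dioxolan-2-yl)ethyl]-3-(triisopropylsilyloxy)cyclohex-3-ene-1-carboxylate | CC(C)[Si](OC1=CC[C@@H](C#C)[C@](C)(C(=O)OCC)[C@H]1CCC2(C)OCCO2)(C(C)C)C(C)C
F8 | step 6 | ent-12, ethyl (1S,2R,6S)-6-ethynyl-1-methyl-2-[2-(2-methyl-1,3-dioxolan-2-yl)ethyl]-3-oxocyclohexane-1-carboxylate | O=C1CC[C@@H](C#C)[C@](C)(C(=O)OCC)[C@H]1CCC2(C)OCCO2
F9 | step 6 | ent-13, ethyl (1R,2S,6S)-6-ethynyl-1-methyl-3-methylidene-2-[2-(2-methyl-1,3-dioxolan-2-yl)ethyl]cyclohexane-1-carboxylate | C=C1CC[C@@H](C#C)[C@](C)(C(=O)OCC)[C@H]1CCC2(C)OCCO2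
F10 | step 6 | ent-14, [(1R,2S,6S)-6-ethynyl-1-methyl-3-methylidene-2-[2-(2-methyl-1,3-dioxolan-2-yl)ethyl]cyclohexyl]methanol | C=C1CC[C@@H](C#C)[C@](C)(CO)[C@H]1CCC2(C)OCCO2
F11 | step 6 | (2S)-2-methoxy-2-phenylacetate of 14 | C=C1CC[C@H](C#C)[C@@](C)(COC(=O)[C@@H](OC)c2ccccc2)[C@@H]1CCC3(C)OCCO3
F12 | step 6 | (2S)-2-methoxy-2-phenylacetate of ent-14 | C=C1CC[C@@H](C#C)[C@](C)(COC(=O)[C@@H](OC)c2ccccc2)[C@H]1CCC3(C)OCCO3
F13 | step 17 | allyl (3R,4S,5S,9R,10S,13E)-3-{2-[bis(2,2,2-trifluoroethoxy)phosphoryl]propanoyloxy}-18-(triisopropylsilyloxy)labda-8(17),13-dien-15-oate | C=C1CC[C@H]2[C@@](C)(CC[C@@H](OC(=O)C(C)P(=O)(OCC(F)(F)F)OCC(F)(F)F)[C@]2(C)CO[Si](C(C)C)(C(C)C)C(C)C)[C@@H]1CC/C(C)=C/C(=O)OCC=C
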